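Its constants are invented; no experiment stands behind them.

Where a flask stops comes first.

all flasks: J 8.3 µM; time 12 min

|  | Z |
|---|---|
| autumn | 0.025 M |
| winter | 0.050 M |
| dusk | 0.10 M |
| midnight | 0.20 M |

    Z.J ⇌ J + D (K1 = 0.042 M, k1 = 12000 /min)
    Z + J ⇌ Z.J (K2 = 8.7 /M, k2 = 1.5 × 10⁵ /M/s)
    2 J → J2 (k3 = 4600 /M/min)

- [D] at the end for autumn, winter, dusk, midnight, in this order
- the course of these numbers from the first flask to the last (falls all the way / falls, then rises / rises all the way / hardly changes / rises, then falls)

**End share.** J carries Z to D through Z.J and comes back from the round, so the two reversible steps multiply. At rest, [D] over [Z] is 0.042 M times 8.7 /M, or 0.365. The part of the charged Z that stands as D at rest is this ratio over one plus the ratio, 26.8 %: the end share, or equilibrium conversion. No charge enters it. In autumn the J charged is hardly any of the Z charged, so Z.J makes no visible dent in the balance.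

**Autumn and winter.** Winter looks like autumn with twice the Z and the same J. By hand, autumn ends at 0.00669 M of D and winter at 0.0134 M, provided each flask gets there.

**The pace.** Z.J goes back to Z at 1.03 × 10⁶ /min, faster than it goes on to D at 12000 /min, so Z.J follows Z and J closely. Free J at the start is then the charged J over one plus the binding term, which at the start is 0.22 in autumn. The closing time is the inverse of free J times 12000 /min times the sum of 8.7 /M and the inverse of 0.042 M. From the start values it comes to 0.376 min in autumn and 0.443 min in winter, longer there because more J sits as Z.J. Meanwhile the charged J, by this step alone, goes to J2 with a first half-life of 13.1 min. Both closing times lie far below that half-life and the 12 min allowed, so by this reckoning autumn and winter both reach the end share while J still works. They differ in the amount of D by the charge of Z.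

**The forecast.** It gives 0.00669 M, 0.01338 M, 0.02676 M and 0.0535 M, course rises all the way, on the ground that “[D] simply doubles with each doubling of Z”. The reckoning above stands at the same values for autumn and winter.

**The result.** The flasks end at 0.00669 M, 0.0134 M, 0.0268 M and 0.0535 M, so the row rises all the way. In autumn that is 26.8 % of the Z charged, against an end share of 26.8 %. In midnight, a tenfold time makes no difference to [D], although J2 has grown to 63.9 % of the catalyst charged by 120 min. The end share times the midnight charge gives 0.0535 M, and midnight stands at 0.0535 M of D, with Z at 73.2 % of its charge.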